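**Retrosynthetic overview**
1. The ester C(=O)–O bond is made last, from alcohol 14 (21-(furan-2-yl)henicosa-14,16-diyn-1-ol) and acid 21 (19-(furan-2-yl)nonadeca-5,7-diynoic acid).
2. The strategy rests on the alkoxy chain (C1' = OCH2, furan on C21'): the diyne C14'≡C15'–C16'≡C17' lies between two unbranched CH2 carbons, C13' and C18'. All four sp carbons are therefore taken from one butadiyne unit (from 9), and C17'–C18' and C13'–C14' are made by two acetylide alkylations with bromides 4 and 8 in one flask.
3. Acid 21 is cut at the C6–C7 sp–sp bond: Cadiot–Chodkiewicz coupling of furyl alkyne 18 with 6-bromohex-5-ynoic acid 20.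
4. No ring is formed and the target has no stereocentre. Furan is lithiated and alkylated once to give bromide 4, which serves both halves: as an electrophile in the key step and, through its Grignard reagent and a copper-catalysed coupling with 1,7-dibromoheptane, as the source of the furyl C11 chain of 18.

Key step: step 5

Remark: bromide 4 is prepared once in step 1 on a scale that supplies both step 5 and step 7.

**Route**

Step 1
Reactants: 1 furan; 2 1,4-dibromobutane
Product: 4 2-(4-bromobutyl)furan, via 2-furyllithium 3 (not isolated)
Conditions: n-BuLi, THF, −78 to 0 °C; then added to 2 (3 equiv), THF, 0 °C to rt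
Reagents that add atoms: n-butyllithium, [Li]CCCC (supplies only the lithium of 3; none of its atoms remains in 4)
Why: α-Lithiation of furan followed by SN2 alkylation of the 2-furyllithium on a primary bromide, with inverse addition to excess dibromide to suppress double substitution.

Step 2
Reactants: 5 tridecanedioic acid
Product: 6 tridecane-1,13-diol
Conditions: LiAlH4, THF, 0 °C to reflux; aqueous work-up
Reagents that add atoms: none
Why: Hydride reduction of both carboxyl groups by LiAlH4 should give the primary diol, no other functional group being present.

Step 3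
Reactants: 6 tridecane-1,13-diol
Product: 7 13-bromotridecan-1-ol
Conditions: 48% aq. HBr, toluene, reflux
Reagents that add atoms: hydrogen bromide, Br
Why: Monobromination of a symmetrical α,ω-diol by SN2 substitution of the protonated alcohol, in which the bromo alcohol passes into the toluene phase and is shielded from a second substitution.

Step 4
Reactants: 7 13-bromotridecan-1-ol
Product: 8 (13-bromotridecyloxy)(tert-butyl)dimethylsilane
Conditions: TBSCl, imidazole, DMF, rt
Reagents that add atoms: tert-butyldimethylsilyl chloride, CC(C)(C)[Si](C)(C)Cl
Why: Imidazole-promoted silylation of a primary alcohol gives an ether that withstands amide and acetylide bases and leaves the primary bromide untouched.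

Step 5
Reactants: 9 1,4-dichlorobut-2-yne; 4 2-(4-bromobutyl)furan; 8 (13-bromotridecyloxy)(tert-butyl)dimethylsilane
Product: 13 tert-butyl{[21-(furan-2-yl)henicosa-14,16-diyn-1-yl]oxy}dimethylsilane, via sodium buta-1,3-diyn-1-ide 10 (not isolated), via 2-(octa-5,7-diyn-1-yl)furan 11 (not isolated), via sodium 8-(furan-2-yl)octa-1,3-diyn-1-ide 12 (not isolated)
Conditions: 9, NaNH2 (3 equiv), liq. NH3, −40 °C; 4 (0.9 equiv), −33 °C; NaNH2 (1 equiv); 8 in THF, −33 °C to rt (NH3 evaporating); NH4Cl quench
Reagents that add atoms: sodium amide, [Na+].[NH2-] (supplies only the sodium of 10 and 12; none of its atoms remains in 13)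
Why: Three equivalents of NaNH2 take 9 through two dehydrochlorinations and one deprotonation, so that only the mono-sodium diynide 10 is present when 4 is added, and SN2 attack of its terminal sp carbon on the primary C–Br bond forms C17'–C18' and gives terminal diyne 11. A fourth equivalent of amide removes the remaining sp C–H, which is far more acidic than any furan or alkyl C–H, and the resulting diynide 12 displaces bromide from 8 to form C13'–C14'. The closest known reaction type is the liquid-ammonia alkylation of alkali-metal butadiynides and 1,3-diynides with primary halides, here run as two alkylations in one flask. No ring is closed and no stereocentre is created. The selectivity needed is hetero- over homo-dialkylation, which is secured by the amide stoichiometry (no dianion before the first bromide, 10 in slight excess over 4) and by adding each bromide only after its anion is fully formed. Both electrophiles are unbranched primary bromides, which favours substitution over elimination, the THF co-solvent keeps lipophilic 8 in solution, and the furan and the silyl ether are inert to amide and acetylide bases.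

Step 6
Reactants: 13 tert-butyl{[21-(furan-2-yl)henicosa-14,16-diyn-1-yl]oxy}dimethylsilane
Product: 14 21-(furan-2-yl)henicosa-14,16-diyn-1-ol
Conditions: TBAF, THF, 0 °C to rt
Reagents that add atoms: none
Why: Fluoride-induced Si–O cleavage driven by the strong Si–F bond should free the primary alcohol, the diyne and the furan being inert to TBAF.

Step 7
Reactants: 4 2-(4-bromobutyl)furan; 15 1,7-dibromoheptane
Product: 17 2-(11-bromoundecyl)furan, via [4-(furan-2-yl)butyl]magnesium bromide 16 (not isolated)
Conditions: Mg, I2 (cat.), THF, rt to 40 °C; then added to 15 (3 equiv), Li2CuCl4 (cat.), THF, −10 °C to rt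
Reagents that add atoms: magnesium, [Mg] (supplies only the magnesium of 16; none of its atoms remains in 17)
Why: Grignard formation from the primary bromide followed by copper-catalysed sp3–sp3 cross-coupling (Kochi coupling) with a primary alkyl bromide should join the C4 and C7 chains, the excess of dibromide limiting double coupling and the furan ring being inert to the alkyl Grignard reagent.

Step 8
Reactants: 17 2-(11-bromoundecyl)furan
Product: 18 2-(tridec-12-yn-1-yl)furan
Conditions: LiC≡CH·H2NCH2CH2NH2, DMSO, 10 °C to rt
Reagents that add atoms: lithium acetylide–ethylenediamine complex, [Li]C#C.NCCN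
Why: SN2 displacement of the primary bromide by lithium acetylide in DMSO (two-carbon alkyne homologation), the dipolar solvent favouring substitution over elimination and the furan being inert.

Step 9
Reactants: 19 hex-5-ynoic acid
Product: 20 6-bromohex-5-ynoic acid
Conditions: Br2, KOH, H2O, 0 °C; then dilute HCl
Reagents that add atoms: bromine, BrBr
Why: Hypobromite bromination of a terminal alkyne through its acetylide in aqueous base is a standard route to ω-bromoalkynoic acids, the carboxylate being a spectator.

Step 10
Reactants: 18 2-(tridec-12-yn-1-yl)furan; 20 6-bromohex-5-ynoic acid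
Product: 21 19-(furan-2-yl)nonadeca-5,7-diynoic acid
Conditions: CuCl (cat.), NH2OH·HCl, 70% aq. EtNH2, MeOH/THF, 0 °C to rt, slow addition of 20; then aq. citric acid, 0 °C
Reagents that add atoms: none
Why: Cadiot–Chodkiewicz coupling, in which the copper acetylide of 18 (monovalent copper kept reduced by hydroxylamine) couples with the bromoalkyne of 20 to form the C6–C7 sp–sp bond, slow addition of 20 limiting its homocoupling.

Step 11
Reactants: 14 21-(furan-2-yl)henicosa-14,16-diyn-1-ol; 21 19-(furan-2-yl)nonadeca-5,7-diynoic acid
Product: 22 21-(furan-2-yl)henicosa-14,16-diyn-1-yl 19-(furan-2-yl)nonadeca-5,7-diynoate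
Conditions: DCC, DMAP (cat.), CH2Cl2, 0 °C to rt
Reagents that add atoms: none
Why: Steglich esterification, in which DCC activates 21 as the O-acylisourea and DMAP relays the acyl group to the unhindered primary alcohol under neutral conditions that spare both diynes and both acid-sensitive furans.

**Compound list**
1 | furan | c1ccoc1 | starting material
2 | 1,4-dibromobutane | BrCCCCBr | starting material
3 | 2-furyllithium | [Li]c1ccco1 | intermediate
4 | 2-(4-bromobutyl)furan | BrCCCCc1ccco1 | intermediate
5 | tridecanedioic acid | OC(=O)CCCCCCCCCCCC(=O)O | starting material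
6 | tridecane-1,13-diol | OCCCCCCCCCCCCCO | intermediate
7 | 13-bromotridecan-1-ol | OCCCCCCCCCCCCCBr | intermediate
8 | (13-bromotridecyloxy)(tert-butyl)dimethylsilane | BrCCCCCCCCCCCCCO[Si](C)(C)C(C)(C)C | intermediate
9 | 1,4-dichlorobut-2-yne | ClCC#CCCl | starting material
10 | sodium buta-1,3-diyn-1-ide | [Na+].[C-]#CC#C | intermediate
11 | 2-(octa-5,7-diyn-1-yl)furan | C#CC#CCCCCc1ccco1 | intermediate
12 | sodium 8-(furan-2-yl)octa-1,3-diyn-1-ide | [Na+].[C-]#CC#CCCCCc1ccco1 | intermediate
13 | tert-butyl{[21-(furan-2-yl)henicosa-14,16-diyn-1-yl]oxy}dimethylsilane | CC(C)(C)[Si](C)(C)OCCCCCCCCCCCCCC#CC#CCCCCc1ccco1 | intermediate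
14 | 21-(furan-2-yl)henicosa-14,16-diyn-1-ol | OCCCCCCCCCCCCCC#CC#CCCCCc1ccco1 | intermediate
15 | 1,7-dibromoheptane | BrCCCCCCCBr | starting material
16 | [4-(furan-2-yl)butyl]magnesium bromide | Br[Mg]CCCCc1ccco1 | intermediate
17 | 2-(11-bromoundecyl)furan | BrCCCCCCCCCCCc1ccco1 | intermediate
18 | 2-(tridec-12-yn-1-yl)furan | C#CCCCCCCCCCCCc1ccco1 | intermediate
19 | hex-5-ynoic acid | OC(=O)CCCC#C | starting material
20 | 6-bromohex-5-ynoic acid | OC(=O)CCCC#CBr | intermediate
21 | 19-(furan-2-yl)nonadeca-5,7-diynoic acid | OC(=O)CCCC#CC#CCCCCCCCCCCCc1ccco1 | intermediate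
22 | 21-(furan-2-yl)henicosa-14,16-diyn-1-yl 19-(furan-2-yl)nonadeca-5,7-diynoate | O=C(CCCC#CC#CCCCCCCCCCCCc1ccco1)OCCCCCCCCCCCCCC#CC#CCCCCc1ccco1 | target

**Step count**
Total: 11 steps. Longest linear sequence: 6 steps (steps 2, 3, 4, 5, 6, 11, from tridecanedioic acid).

**Steps most likely to fail**

Step 5 (key step). Proton exchange among 10, 11 and 12 in ammonia may scramble the alkylation pattern towards symmetrical dialkylation, and the second displacement may stall because 8 dissolves poorly. The fallback sets out from 8 and 4 and comes back at 13; it builds the diyne by sp–sp coupling instead of double alkylation. Bromide 8 is treated with LiC≡CH·H2NCH2CH2NH2 in DMSO to give tert-butyl(dimethyl)(pentadec-14-yn-1-yloxy)silane F1, and bromide 4 in the same way gives 2-(hex-5-yn-1-yl)furan F2. F1, which carries no furan, is brominated at the alkyne terminus with NBS and catalytic AgNO3 in acetone to [(15-bromopentadec-14-yn-1-yl)oxy](tert-butyl)dimethylsilane F3. Cadiot–Chodkiewicz coupling of F3 with F2 (CuCl, NH2OH·HCl, EtNH2, MeOH/THF) should then give 13.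

Step 10. Reductive homocoupling of the bromoalkynoate and binding of the copper catalyst by the carboxylate may leave 18 unconsumed. The fallback sets out from 18 and comes back at 21; it exchanges the roles of the partners so that the acid carries the terminal alkyne. 18 is deprotonated with n-BuLi in THF at −78 °C to lithium 13-(furan-2-yl)tridec-1-yn-1-ide F4, which is quenched with I2 to give 2-(13-iodotridec-12-yn-1-yl)furan F5, so the furan never meets an electrophilic bromine source. F5 is then coupled with hex-5-ynoic acid 19 (CuCl, NH2OH·HCl, EtNH2, MeOH/THF) to give 21.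

Step 3. Over-bromination to the dibromide and incomplete conversion may both arise because the two hydroxyl groups are identical. The fallback sets out from 6 and comes back at 8; it reverses the order of bromination and silylation so that desymmetrisation rests on precipitation of a monoalkoxide. 6 is treated with one equivalent of NaH in THF to form sodium 13-hydroxytridecan-1-olate F6, which is silylated with one equivalent of TBSCl to 13-[(tert-butyldimethylsilyl)oxy]tridecan-1-ol F7. Appel bromination of F7 (CBr4, PPh3, CH2Cl2, 0 °C) then gives 8 directly.

**Further compounds**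
F1 | step 5 | tert-butyl(dimethyl)(pentadec-14-yn-1-yloxy)silane | C#CCCCCCCCCCCCCCO[Si](C)(C)C(C)(C)C
F2 | step 5 | 2-(hex-5-yn-1-yl)furan | C#CCCCCc1ccco1
F3 | step 5 | [(15-bromopentadec-14-yn-1-yl)oxy](tert-butyl)dimethylsilane | BrC#CCCCCCCCCCCCCCO[Si](C)(C)C(C)(C)C
F4 | step 10 | lithium 13-(furan-2-yl)tridec-1-yn-1-ide | [Li]C#CCCCCCCCCCCCc1ccco1
F5 | step 10 | 2-(13-iodotridec-12-yn-1-yl)furan | IC#CCCCCCCCCCCCc1ccco1
F6 | step 3 | sodium 13-hydroxytridecan-1-olate | [Na+].[O-]CCCCCCCCCCCCCO
F7 | step 3 | 13-[(tert-butyldimethylsilyl)oxy]tridecan-1-ol | OCCCCCCCCCCCCCO[Si](C)(C)C(C)(C)C
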